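Assumption: the target is the (3S) enantiomer encoded in the SMILES, 1-[(3S)-3,5,7-trihydroxy-2,2,6-trimethylchroman-8-yl]-3-phenylpropan-1-one. Chroman numbering (O1, C2, C3, C4, C4a, C5 to C8, C8a) is used for all bicyclic compounds.

## The problem

The target 18 is a chroman whose benzene ring is substituted at every position: hydroxyls at C5 and C7, a methyl at C6, a 3-phenylpropanoyl group at C8, and the pyran ring fused across C4a–C8a with O1 on the carbon next to the acyl group. The pyran ring holds a quaternary C2 (two methyls and O1), a secondary carbinol at C3 and a methylene at C4. C3 is the only stereocentre (S), so no second centre can relay chirality to it and its configuration must come from a chiral reagent or catalyst acting on a prochiral C3. The arene is an acylated methylphloroglucinol, easily oxidised as a free polyphenol. The tertiary alkyl aryl ether O1–C2 can ionise under strong acid, the more so once the C8 carbonyl can chelate a Lewis acid, and the C3 carbinol can be lost by elimination towards benzylic C4. The regiochemistry of a hexasubstituted benzene is safest when decided on a symmetric precursor, here a 3,5-dioxygenated 4-methylphenol whose two ortho carbons are equivalent. The enabling feature is that C4 is a single methylene between C4a and C3: removing it joins C3 to the arene and leaves a 2,2-dimethylbenzofuran-3-one, whose carbonyl sits on the carbon that must become the carbinol. One intramolecular acylation of an aryloxyisobutyric acid delivers that ketone together with O1, C2 and both methyls, and reinserting the carbon by diazoalkane homologation with aryl migration gives the chroman with the C3 oxygen in place as a ketone.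

## Retrosynthesis

**18 to 17.** The two O–CH3 bonds at C5 and C7 are cut last. Methyl ethers are chosen because they survive every acid, Lewis acid and hydride used before, and because unmasking at the end keeps the air-sensitive diphenol out of all earlier steps. Precursor 17 differs from 18 only by the two methyls. The forward reaction must cleave two aryl methyl ethers without opening O1–C2 and without touching the C3 carbinol.

**17 to 13 and 14.** The C8–acyl bond is cut. In 13, C8 is the only unsubstituted ring carbon and lies ortho to O1, ortho to the 7-methoxy group and para to the 5-methoxy group, so a Friedel–Crafts acylation has no regiochemical choice. Placing the side chain earlier would put a second ketone into the homologation and the reduction and would make the arene a poorer migrating group. The C3 hydroxyl would be acylated by 14 in any case, so this is done on purpose: two equivalents of 14 give ester 16 by way of 15, and saponification returns the carbinol in 17. The forward step must acylate the ring faster than 14 cyclises onto its own phenyl ring.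

**13 to 12.** The C3–H bond is cut, so the stereocentre comes from enantioselective reduction of ketone 12. The carbonyl is flanked by a quaternary carbon (C2) and a methylene (C4), the size difference on which oxazaborolidine-catalysed borane reduction relies. A transfer hydrogenation with RuCl(p-cymene)(TsDPEN), which works best with an aryl group directly on the carbonyl carbon, has less to hold on to here. Precursor 12 is achiral.

**12 to 9 and 10 (key disconnection).** The bonds C3–C4 and C4–C4a are cut, so C4 is taken out and C3 is joined to the arene. Neighbouring cuts, O1–C2 with C4–C4a or C3–C4 with O1–C2, lead to the prenyl, epoxide and quinone methide logic discussed below. This cut leaves the benzofuran-3-one 9, in which the whole oxygenation pattern and the gem-dimethyl group are already fixed, and the one-carbon reagent 10. The forward reaction must add a diazoalkane to a deactivated carbonyl, move the aryl carbon and not C2, and stop after one homologation.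

**9 to 7.** The aryl–carbonyl bond C3–C3a is cut. Intramolecular Friedel–Crafts acylation of acid 7, through mixed anhydride 8, can only strike one of two equivalent ortho carbons, each activated by three oxygen substituents. Precursor 7 is an open-chain acid with no ring besides the benzene.

**7 to 4 and 5.** The ether bond between the phenol oxygen and the quaternary carbon is cut. Alkylation of phenol 4 with bromo ester 5 gives ester 6, which is saponified to 7. This puts O1, C2 and both methyls in place with two standard reactions.

**4 to 1 and 2.** The phenol C–O bond is cut. Sterically controlled C–H borylation of 1 with 2 occurs at the only C–H bond without an ortho neighbour, and boronate 3 is oxidised in the same flask. The symmetric phenol 4 thus comes from a cheap arene in one operation.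

## Roads not taken

**Alternative 1:** The cut is C3–C4 together with O1–C2, with C2 at the lactone oxidation level.
- **Forward key step:** the ortho-quinone methide A3, released by base from the sulfone A2, is trapped by the chiral ammonium enolate made from (benzyloxy)acetyl chloride A4 and a cinchona-derived Lewis base. This gives the lactone A1 and sets C3 in the ring-forming event.
- **Merits:** ring formation and stereocontrol are merged, no diazo reagent is needed, and the C3 oxygen arrives as a benzyl ether. That is better than in the chosen plan, where the C3 hydroxyl has to be carried through the C8 acylation as an ester.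
- **Weak points:** A3 carries two alkoxy donors and is a stabilised, sluggish acceptor prone to self-condensation. The α-alkoxy aryl ester stereocentre of A1 is epimerisable under the amine base. C2 arrives as a carbonyl, so the gem-dimethyl group needs double methyl addition and an acid-mediated re-closure through a tertiary cation next to C3. Debenzylation, C8 acylation and demethylation still follow.
- **Comparison:** the chosen plan spends a separate step on the stereocentre, but every carbon of the pyran ring is at its final substitution level after the key step and no intermediate has an epimerisable centre.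

**Alternative 2:** The cut is C4a–C4 together with O1–C2.
- **Forward key step:** the acylphloroglucinol monobenzyl ether A6 condenses with 3-methylbut-2-enal A7 under amine acetate catalysis (condensation, then oxa-6π electrocyclisation) to give chromene A5. Only one ring carbon is free, so the regiochemistry is fixed.
- **Completion:** asymmetric epoxidation with a chiral (salen)MnCl complex would give the (3S,4S)-epoxide A8. Hydrogenolysis could then open the benzylic C4–O bond and remove the benzyl group in one step.
- **Merits:** this road is shorter than the chosen one, carries the side chain from the start, and its enantioselective step has the best precedent for 2,2-dimethylchromenes. In both respects it is superior on paper.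
- **Weak points:** A5 is a free phenol on a C-methylated acylphloroglucinol, and oxidants that epoxidise the alkene can also dearomatise such rings. In A8 the benzylic C4–O bond is activated by para and ortho oxygen donors and ionises readily, leading to diols or, by hydride shift, to the 3-ketone with loss of the stereocentre. A6 needs selective benzylation of one of three hydroxyls of a costlier phloroglucinol.
- **Comparison:** the chosen plan sets robustness against brevity. No oxidant meets the electron-rich arene, the phenols stay methylated until the last step, and C3 is carried as a ketone and then a stable carbinol.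

**Alternative 3:** The cut is C3–C4 with C4 at the ketone level.
- **Forward key step:** a chiral triazolium-derived carbene converts the aryl aldehyde of dialdehyde A10 into its acyl anion equivalent, which adds to the aliphatic aldehyde and gives the ketol A9. Its (3R) descriptor denotes the same spatial arrangement as (3S) in 18, because C4 outranks C2 while it is a carbonyl.
- **Merits:** ring closure and stereocentre come in one organocatalytic step, the acceptor aldehyde cannot enolise, and A10 derives from the same aryl ether family as 6.
- **Weak points:** the aryl aldehyde has two ortho oxygens and a para methoxy group, so it is hindered and electron-rich and forms the acyl anion equivalent slowly. The roles of the two aldehydes may invert. A9 is an α-ketol that can racemise through its enediol under the basic conditions. The C4 carbonyl must then be removed by reduction and benzylic deoxygenation next to the C3 carbinol, and making A10 needs formylation and redox adjustment.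
- **Comparison:** the chosen plan delivers C4 as a methylene and C3 as a ketone in one event, so nothing has to be deleted afterwards. It pays with the use of a diazoalkane and a separate reduction.

Key step: step 5

## Route

Step 1
Reactants: 1 2,6-dimethoxytoluene; 2 bis(pinacolato)diboron
Product: 4 3,5-dimethoxy-4-methylphenol, via aryl pinacol boronate 3 (not isolated)
Conditions: [Ir(OMe)(cod)]2 (cat.), 4,4'-di-tert-butyl-2,2'-bipyridine (cat.), THF, 80 °C; then aq. H2O2, NaOH, 0 °C to rt
Reagents that add atoms: hydrogen peroxide, OO
Why: Iridium-catalysed C–H borylation is governed by sterics and takes the only C–H bond of 1 without an ortho substituent (para to the methyl); basic peroxide then oxidises the C–B bond with 1,2-aryl shift from boron to oxygen, a one-pot C–H borylation/oxidation established for 1,2,3-trisubstituted benzenes.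

Step 2
Reactants: 4 3,5-dimethoxy-4-methylphenol; 5 ethyl 2-bromo-2-methylpropanoate
Product: 6 ethyl 2-(3,5-dimethoxy-4-methylphenoxy)-2-methylpropanoate
Conditions: Cs2CO3, DMF, 60 °C (excess 5)
Reagents that add atoms: none
Why: Williamson ether synthesis with an α-bromo ester, the standard route to aryloxyisobutyrates; the excess of 5 makes up for its elimination to ethyl methacrylate.

Step 3
Reactants: 6 ethyl 2-(3,5-dimethoxy-4-methylphenoxy)-2-methylpropanoate
Product: 7 2-(3,5-dimethoxy-4-methylphenoxy)-2-methylpropanoic acid
Conditions: LiOH·H2O, THF/MeOH/H2O, 50 °C; then 1 M HCl
Reagents that add atoms: lithium hydroxide, [Li+].[OH-]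
Why: Ester saponification; the aryl ethers are inert to hydroxide and acidification gives the free acid.

Step 4
Reactants: 7 2-(3,5-dimethoxy-4-methylphenoxy)-2-methylpropanoic acid
Product: 9 4,6-dimethoxy-2,2,5-trimethylbenzofuran-3(2H)-one, via mixed trifluoroacetic anhydride 8 (not isolated)
Conditions: (CF3CO)2O, CH2Cl2, 0 °C to rt
Reagents that add atoms: none
Why: Intramolecular Friedel–Crafts acylation through mixed anhydride 8: the carbon attacked is ortho to the tether oxygen, ortho to one methoxy group and para to the other, the two ortho carbons are equivalent, and the gem-dimethyl group favours the five-membered closure; the mild anhydride activation avoids a free tertiary acylium ion that could lose CO.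

Step 5
Reactants: 9 4,6-dimethoxy-2,2,5-trimethylbenzofuran-3(2H)-one; 10 (trimethylsilyl)diazomethane
Product: 12 5,7-dimethoxy-2,2,6-trimethylchroman-3-one, via 4-silyl chroman-3-one 11 (not isolated)
Conditions: BF3·OEt2 (1.5 equiv), 10 (2 M in hexanes), CH2Cl2, −78 to −20 °C; then 1 M HCl, THF, rt
Reagents that add atoms: none
Why: BF3 coordinates to the C3 carbonyl of 9, the diazo carbon of 10 adds to it, and the β-oxido diazonium ion loses N2 while the bond anti to the leaving group migrates; when the aryl carbon C3a migrates, C4–C4a forms in the same event as C3–C4 and gives the α-silyl ketone 11, which aqueous acid protodesilylates to 12. The closest known reaction type is the Lewis-acid-promoted homologation of benzo-fused cyclic aryl ketones with trimethylsilyldiazomethane, a Tiffeneau–Demjanov-type ring enlargement known for indan-1-ones (to 2-tetralones) and 1-tetralones (to 2-benzosuberones); 9 is a more deactivated member of that class. The six-membered ring does not form by an end-to-end cyclisation but by a 1,2-shift that inserts one carbon into the existing five-membered ring, so no strained or large-ring transition state is involved. No stereocentre survives the step, since the silyl-bearing C4 of 11 becomes a methylene. The step needs aryl migration in preference to migration of C2: the migrating aryl carbon has two ortho oxygens and a para methoxy group and can bridge through a phenonium-like transition state, whereas C2 is quaternary and carries the electronegative O1. It also needs a single homologation, which the silyl group secures because 11 (or its silyl enol ether tautomer) is too hindered and too enolised to add a second diazoalkane. The carbonyl is deactivated by three conjugated oxygen donors and hindered by C2, which is why more than one equivalent of BF3·OEt2 is used and the mixture is warmed only as far as needed.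

Step 6
Reactants: 12 5,7-dimethoxy-2,2,6-trimethylchroman-3-one
Product: 13 (3S)-5,7-dimethoxy-2,2,6-trimethylchroman-3-ol
Conditions: (R)-2-methyl-CBS-oxazaborolidine (cat.), BH3·SMe2, THF, −20 °C, slow addition of 12; then MeOH
Reagents that add atoms: none
Why: Corey–Bakshi–Shibata reduction: the oxazaborolidine–borane complex binds the carbonyl oxygen anti to the larger flank, here quaternary C2 against the C4 methylene, and delivers hydride intramolecularly to one face; the (R)-catalyst, which gives (S)-alcohols from tert-alkyl methyl ketones, should give the (3S)-carbinol because C2 takes the place of the tert-alkyl group in both size and CIP rank.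

Step 7
Reactants: 13 (3S)-5,7-dimethoxy-2,2,6-trimethylchroman-3-ol; 14 3-phenylpropanoyl chloride
Product: 16 (3S)-5,7-dimethoxy-2,2,6-trimethyl-8-(3-phenylpropanoyl)chroman-3-yl 3-phenylpropanoate, via chromanyl 3-phenylpropanoate 15 (not isolated)
Conditions: 14 (2.5 equiv), SnCl4, CH2Cl2, −20 °C to rt
Reagents that add atoms: none
Why: Lewis-acid-promoted acylation with two equivalents of 14: the C3 hydroxyl is esterified first and the ring is then acylated at C8 (Friedel–Crafts acylation), the only unsubstituted position, activated by O1 and the 7-methoxy group ortho and the 5-methoxy group para to it; the electron-rich ring should outrun cyclisation of 14 to indan-1-one, and SnCl4 at low temperature is too mild to cleave the methyl ethers.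

Step 8
Reactants: 16 (3S)-5,7-dimethoxy-2,2,6-trimethyl-8-(3-phenylpropanoyl)chroman-3-yl 3-phenylpropanoate
Product: 17 1-[(3S)-3-hydroxy-5,7-dimethoxy-2,2,6-trimethylchroman-8-yl]-3-phenylpropan-1-one
Conditions: LiOH·H2O, THF/MeOH/H2O, rt; then 1 M HCl
Reagents that add atoms: none
Why: Saponification of the carboxylic ester; the hindered aryl ketone and the ethers are inert and the C3–O bond is not broken, so the configuration is retained.

Step 9
Reactants: 17 1-[(3S)-3-hydroxy-5,7-dimethoxy-2,2,6-trimethylchroman-8-yl]-3-phenylpropan-1-one
Product: 18 1-[(3S)-3,5,7-trihydroxy-2,2,6-trimethylchroman-8-yl]-3-phenylpropan-1-one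
Conditions: BBr3, CH2Cl2, −78 to 0 °C; then H2O
Reagents that add atoms: none
Why: Lewis-acid ether cleavage: the 7-methoxy group is removed with chelation help from the C8 carbonyl and the 5-methoxy group, twisted out of plane by its two ortho neighbours, by bromide attack on its boron-complexed methyl; the C3 hydroxyl is held as a borate whose inductive pull disfavours ionisation of O1–C2, and it returns on hydrolysis with its configuration unchanged.

## Compound list

1 | 2,6-dimethoxytoluene | COc1cccc(OC)c1C | starting material
2 | bis(pinacolato)diboron | CC1(C)OB(OC1(C)C)B1OC(C)(C)C(C)(C)O1 | starting material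
3 | 2-(3,5-dimethoxy-4-methylphenyl)-4,4,5,5-tetramethyl-1,3,2-dioxaborolane | COc1cc(B2OC(C)(C)C(C)(C)O2)cc(OC)c1C | intermediate
4 | 3,5-dimethoxy-4-methylphenol | COc1cc(O)cc(OC)c1C | intermediate
5 | ethyl 2-bromo-2-methylpropanoate | CCOC(=O)C(C)(C)Br | starting material
6 | ethyl 2-(3,5-dimethoxy-4-methylphenoxy)-2-methylpropanoate | CCOC(=O)C(C)(C)Oc1cc(OC)c(C)c(OC)c1 | intermediate
7 | 2-(3,5-dimethoxy-4-methylphenoxy)-2-methylpropanoic acid | COc1cc(OC(C)(C)C(=O)O)cc(OC)c1C | intermediate
8 | 2-(3,5-dimethoxy-4-methylphenoxy)-2-methylpropanoic trifluoroacetic anhydride | COc1cc(OC(C)(C)C(=O)OC(=O)C(F)(F)F)cc(OC)c1C | intermediate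
9 | 4,6-dimethoxy-2,2,5-trimethylbenzofuran-3(2H)-one | COc1cc2OC(C)(C)C(=O)c2c(OC)c1C | intermediate
10 | (trimethylsilyl)diazomethane | C[Si](C)(C)C=[N+]=[N-] | starting material
11 | 5,7-dimethoxy-2,2,6-trimethyl-4-(trimethylsilyl)chroman-3-one (racemic at C4) | COc1cc2OC(C)(C)C(=O)C([Si](C)(C)C)c2c(OC)c1C | intermediate
12 | 5,7-dimethoxy-2,2,6-trimethylchroman-3-one | COc1cc2OC(C)(C)C(=O)Cc2c(OC)c1C | intermediate
13 | (3S)-5,7-dimethoxy-2,2,6-trimethylchroman-3-ol | COc1cc2OC(C)(C)[C@@H](O)Cc2c(OC)c1C | intermediate
14 | 3-phenylpropanoyl chloride | O=C(Cl)CCc1ccccc1 | starting material
15 | (3S)-5,7-dimethoxy-2,2,6-trimethylchroman-3-yl 3-phenylpropanoate | COc1cc2OC(C)(C)[C@@H](OC(=O)CCc3ccccc3)Cc2c(OC)c1C | intermediate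
16 | (3S)-5,7-dimethoxy-2,2,6-trimethyl-8-(3-phenylpropanoyl)chroman-3-yl 3-phenylpropanoate | Cc1c(OC)c2c(c(C(=O)CCc3ccccc3)c1OC)OC(C)(C)[C@@H](OC(=O)CCc4ccccc4)C2 | intermediate
17 | 1-[(3S)-3-hydroxy-5,7-dimethoxy-2,2,6-trimethylchroman-8-yl]-3-phenylpropan-1-one | Cc1c(OC)c2c(c(C(=O)CCc3ccccc3)c1OC)OC(C)(C)[C@@H](O)C2 | intermediate
18 | 1-[(3S)-3,5,7-trihydroxy-2,2,6-trimethylchroman-8-yl]-3-phenylpropan-1-one | Cc1c(O)c2c(c(C(=O)CCc3ccccc3)c1O)OC(C)(C)[C@@H](O)C2 | target

## Step count and risks

Total step count: 9. Longest linear sequence: 9 steps (1 to 18).

**Step 5 (key step).** The most likely failure is that the diazoalkane does not add to the carbonyl, which is deactivated by three conjugated oxygen donors and shielded by the C2 methyls and the 4-methoxy group, so that the reagent is consumed by the Lewis acid instead. A second risk is competing migration of the quaternary carbon, which would enlarge the ring on the wrong side. The fallback keeps the one-carbon insertion with aryl migration but uses an alkene as the carrier. It sets out from 9: Wittig methylenation with Ph3P=CH2 in hot toluene should give 4,6-dimethoxy-2,2,5-trimethyl-3-methylidene-2,3-dihydro-1-benzofuran F1. Treatment of F1 with PhI(OH)OTs in 95% methanol is the known oxidative ring expansion of exocyclic methylene benzocycloalkanes: the trivalent iodine reagent adds to the alkene terminus, methanol caps the benzylic cation, and the aryl group migrates as iodobenzene leaves. Hydrolysis then gives 12, where the fallback rejoins the route.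

**Step 4.** The risk is ionisation of the activated acid to a tertiary α-aryloxy acylium ion that loses CO and fragments back to the phenol, or intermolecular acylation at higher concentration. The fallback reverses the order of bond formation and sets out from 4. Acylation of 4 ortho to the hydroxyl with 2-bromo-2-methylpropanoyl bromide and TiCl4 should give 2-bromo-1-(6-hydroxy-2,4-dimethoxy-3-methylphenyl)-2-methylpropan-1-one F2. K2CO3 in acetone then closes the furanone ring by intramolecular O-alkylation of the α-bromo ketone and returns to the route at 9.

**Step 6.** The risk is poor facial selectivity, should the catalyst not distinguish the O1-bearing quaternary carbon from the benzylic methylene well enough, or should uncatalysed borane reduction compete. The fallback replaces asymmetric induction by resolution and sets out from 12. NaBH4 reduction gives racemic 5,7-dimethoxy-2,2,6-trimethylchroman-3-ol F3. Esterification with (1S)-camphanic chloride gives the diastereomeric esters (3S)-5,7-dimethoxy-2,2,6-trimethylchroman-3-yl (1S,4R)-camphanate F4 and (3R)-5,7-dimethoxy-2,2,6-trimethylchroman-3-yl (1S,4R)-camphanate F5, which are separated by crystallisation or chromatography. Saponification of F4 with LiOH returns to the route at 13.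

**Step 9.** The risk is opening of the O1–C2 ether when boron is chelated between the C8 carbonyl and O1, or substitution at C3 through the borate on warming. The fallback unmasks the phenols before the carbonyl is present and sets out from 13. BBr3 should give (3S)-2,2,6-trimethylchromane-3,5,7-triol F6. A Houben–Hoesch reaction of F6 with 3-phenylpropanenitrile (HCl, ZnCl2, Et2O) at the only free ring carbon gives 1-[(3S)-3,5,7-trihydroxy-2,2,6-trimethylchroman-8-yl]-3-phenylpropan-1-iminium chloride F7, which warm water hydrolyses. The fallback reaches the route again at 18 and makes steps 7 and 8 unnecessary.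

## Further compounds

F1 | step 5 | 4,6-dimethoxy-2,2,5-trimethyl-3-methylidene-2,3-dihydro-1-benzofuran | COc1cc2OC(C)(C)C(=C)c2c(OC)c1C
F2 | step 4 | 2-bromo-1-(6-hydroxy-2,4-dimethoxy-3-methylphenyl)-2-methylpropan-1-one | COc1cc(O)c(C(=O)C(C)(C)Br)c(OC)c1C
F3 | step 6 | racemic 5,7-dimethoxy-2,2,6-trimethylchroman-3-ol | COc1cc2OC(C)(C)C(O)Cc2c(OC)c1C
F4 | step 6 | (3S)-5,7-dimethoxy-2,2,6-trimethylchroman-3-yl (1S,4R)-camphanate | COc1cc2OC(C)(C)[C@@H](OC(=O)[C@@]34CC[C@@](C)(C(=O)O3)C4(C)C)Cc2c(OC)c1C
F5 | step 6 | (3R)-5,7-dimethoxy-2,2,6-trimethylchroman-3-yl (1S,4R)-camphanate | COc1cc2OC(C)(C)[C@H](OC(=O)[C@@]34CC[C@@](C)(C(=O)O3)C4(C)C)Cc2c(OC)c1C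
F6 | step 9 | (3S)-2,2,6-trimethylchromane-3,5,7-triol | Cc1c(O)cc2OC(C)(C)[C@@H](O)Cc2c1O
F7 | step 9 | 1-[(3S)-3,5,7-trihydroxy-2,2,6-trimethylchroman-8-yl]-3-phenylpropan-1-iminium chloride | Cc1c(O)c2c(c(C(=[NH2+])CCc3ccccc3)c1O)OC(C)(C)[C@@H](O)C2.[Cl-]
A1 | alternative 1 | (3S)-3-(benzyloxy)-5,7-dimethoxy-6-methylchroman-2-one | COc1cc2OC(=O)[C@@H](OCc3ccccc3)Cc2c(OC)c1C
A2 | alternative 1 | 3,5-dimethoxy-4-methyl-2-[(4-methylbenzenesulfonyl)methyl]phenol | COc1cc(O)c(CS(=O)(=O)c2ccc(C)cc2)c(OC)c1C
A3 | alternative 1 | 3,5-dimethoxy-4-methyl-6-methylidenecyclohexa-2,4-dien-1-one | COC1=CC(=O)C(=C)C(OC)=C1C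
A4 | alternative 1 | (benzyloxy)acetyl chloride | O=C(Cl)COCc1ccccc1
A5 | alternative 2 | 1-[5-(benzyloxy)-7-hydroxy-2,2,6-trimethyl-2H-chromen-8-yl]-3-phenylpropan-1-one | Cc1c(O)c(C(=O)CCc2ccccc2)c2OC(C)(C)C=Cc2c1OCc1ccccc1
A6 | alternative 2 | 1-[4-(benzyloxy)-2,6-dihydroxy-3-methylphenyl]-3-phenylpropan-1-one | Cc1c(O)c(C(=O)CCc2ccccc2)c(O)cc1OCc1ccccc1
A7 | alternative 2 | 3-methylbut-2-enal | CC(C)=CC=O
A8 | alternative 2 | 1-[(3S,4S)-5-(benzyloxy)-3,4-epoxy-7-hydroxy-2,2,6-trimethylchroman-8-yl]-3-phenylpropan-1-one | Cc1c(O)c(C(=O)CCc2ccccc2)c2OC(C)(C)[C@H]3O[C@H]3c2c1OCc1ccccc1
A9 | alternative 3 | (3R)-3-hydroxy-5,7-dimethoxy-2,2,6-trimethylchroman-4-one | COc1cc2OC(C)(C)[C@@H](O)C(=O)c2c(OC)c1C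
A10 | alternative 3 | 2-(2-formyl-3,5-dimethoxy-4-methylphenoxy)-2-methylpropanal | COc1cc(OC(C)(C)C=O)c(C=O)c(OC)c1C
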